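The plan rests on cutting the lower C4–C4a bond. In the dihydroflavonol half the ketone carbon C4 is bonded to ring D at C4a, the carbon ortho to the ring F ether oxygen O1. A bromine at C4a is exchanged for lithium, and the aryl anion acylates a Weinreb amide that ends the O1–C2–C3 chain. This single operation closes ring F and installs the ketone, while lower C2 and C3, set earlier by an epoxide opening, are left alone. The cyclisation substrate is the perbenzylated upper 4-arylflavan whose ring D carries bromine and, on the neighbouring oxygen, an anti-configured 2-benzyloxy-3-aryl-propanoic N-methoxy-N-methyl amide.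

Key step: step 17

Assumption: in step 2 the (R)-configured ligand is taken to give the 2S product, by analogy with the sense found for cyclic enones; if the sense proves opposite, the antipodal ligand is used. Ring letters: A, C, B are the benzo, pyran and pendant aryl rings of the upper flavan; D, F, E are those of the lower unit.

Step 1
Reactants: 1 7-hydroxychromone
Product: 2 7-(benzyloxy)-4H-chromen-4-one
Conditions: BnBr, K2CO3, DMF, rt
Reagents that add atoms: benzyl bromide, BrCc1ccccc1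
Why: Williamson ether synthesis on the only acidic site, with a base too weak to open the pyranone ring.

Step 2
Reactants: 2 7-(benzyloxy)-4H-chromen-4-one; 3 [3,4,5-tris(benzyloxy)phenyl]boronic acid
Product: 4 (2S)-7-(benzyloxy)-2-[3,4,5-tris(benzyloxy)phenyl]chroman-4-one
Conditions: Pd(OCOCF3)2 (5 mol %), (R)-t-BuPyOx (6 mol %), NH4PF6 (30 mol %), H2O (5 equiv), ClCH2CH2Cl, 60 °C
Reagents that add atoms: none
Why: Asymmetric conjugate addition of an arylboronic acid to a chromone (Hayashi–Miyaura-type 1,4-addition under cationic palladium–pyridinooxazoline catalysis) is an established flavanone synthesis, in which C2 is set by ligand-controlled face selection during aryl insertion and water protonates the palladium enolate before β-hydride elimination can give the flavone.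

Step 3
Reactants: 5 3-(benzyloxy)phenol
Product: 6 1-(benzyloxy)-3-(methoxymethoxy)benzene
Conditions: MOMCl, i-Pr2NEt, CH2Cl2, 0 °C → rt
Reagents that add atoms: chloromethyl methyl ether, COCCl
Why: O-alkylation of the phenol gives a MOM ether that is the stronger ortho-director for step 4 and, unlike benzyl, is removable by mild acid, so the two ring D oxygens are differentiated from the outset.

Step 4
Reactants: 6 1-(benzyloxy)-3-(methoxymethoxy)benzene; 4 (2S)-7-(benzyloxy)-2-[3,4,5-tris(benzyloxy)phenyl]chroman-4-one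
Product: 9 (2S)-7-(benzyloxy)-4-[2-(benzyloxy)-6-(methoxymethoxy)phenyl]-2-[3,4,5-tris(benzyloxy)phenyl]chroman-4-ol (both C4 epimers), via aryllithium 7 (not isolated), via arylcerium dichloride 8 (not isolated)
Conditions: 6, n-BuLi, THF, 0 °C; CeCl3, THF, −78 °C; then 4, −78 → −40 °C; H2O
Reagents that add atoms: none
Why: Directed ortho-metalation occurs at the carbon flanked by OMOM and OBn, and the derived organocerium (Imamoto-type 1,2-addition) is nucleophilic but weakly basic, so it should add to the C4 ketone without enolising it or opening the pyranone ring, leaving C2 untouched and giving a C4 carbinol mixture that is erased in step 5.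

Step 5
Reactants: 9 (2S)-7-(benzyloxy)-4-[2-(benzyloxy)-6-(methoxymethoxy)phenyl]-2-[3,4,5-tris(benzyloxy)phenyl]chroman-4-ol
Product: 10 (2S)-7-(benzyloxy)-4-[2-(benzyloxy)-6-(methoxymethoxy)phenyl]-2-[3,4,5-tris(benzyloxy)phenyl]-2H-chromene
Conditions: PPTS (cat.), 4 Å MS, PhMe, 50 °C
Reagents that add atoms: none
Why: E1 dehydration of a tertiary, doubly benzylic alcohol whose cation is stabilised by the para 7-benzyloxy group can only place the alkene at C3=C4, and the buffered acid is too mild to cleave the aryl MOM ether or ionise C2.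

Step 6
Reactants: 10 (2S)-7-(benzyloxy)-4-[2-(benzyloxy)-6-(methoxymethoxy)phenyl]-2-[3,4,5-tris(benzyloxy)phenyl]-2H-chromene
Product: 12 (2R,3S,4S)-7-(benzyloxy)-4-[2-(benzyloxy)-6-(methoxymethoxy)phenyl]-2-[3,4,5-tris(benzyloxy)phenyl]chroman-3-ol, via C3 alkylborane 11 (not isolated)
Conditions: BH3·THF, THF, 0 °C → rt; then NaOH, H2O2, H2O, 0 °C → rt
Reagents that add atoms: hydrogen peroxide, OO
Why: Brown hydroboration–oxidation adds H and B syn across C3=C4 with boron at the less substituted C3 and from the face opposite the C2 aryl group, so that after oxidation with retention the 3-hydroxyl is trans to both aryl substituents, which sets C3 (S) and C4 (S) under control of C2 as known for flav-3-enes.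

Step 7
Reactants: 12 (2R,3S,4S)-7-(benzyloxy)-4-[2-(benzyloxy)-6-(methoxymethoxy)phenyl]-2-[3,4,5-tris(benzyloxy)phenyl]chroman-3-ol
Product: 13 (2R,3S,4S)-3,7-bis(benzyloxy)-4-[2-(benzyloxy)-6-(methoxymethoxy)phenyl]-2-[3,4,5-tris(benzyloxy)phenyl]chromane
Conditions: NaH, BnBr, n-Bu4NI (cat.), DMF, 0 °C → rt
Reagents that add atoms: benzyl bromide, BrCc1ccccc1
Why: Williamson benzylation of the only free hydroxyl, in a molecule with no carbon acid that the alkoxide could epimerise.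

Step 8
Reactants: 13 (2R,3S,4S)-3,7-bis(benzyloxy)-4-[2-(benzyloxy)-6-(methoxymethoxy)phenyl]-2-[3,4,5-tris(benzyloxy)phenyl]chromane
Product: 14 3-(benzyloxy)-2-[(2R,3S,4S)-3,7-bis(benzyloxy)-2-[3,4,5-tris(benzyloxy)phenyl]chroman-4-yl]phenol
Conditions: HCl (cat.), MeOH–THF, 40 °C
Reagents that add atoms: none
Why: Acid-catalysed acetal exchange removes the phenolic MOM group as dimethoxymethane, while the benzyl ethers and the C4–aryl bond of this 5-deoxy flavan, which lacks the phloroglucinol activation that makes such bonds acid-labile, should be retained.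

Step 9
Reactants: 14 3-(benzyloxy)-2-[(2R,3S,4S)-3,7-bis(benzyloxy)-2-[3,4,5-tris(benzyloxy)phenyl]chroman-4-yl]phenol
Product: 15 3-(benzyloxy)-6-bromo-2-[(2R,3S,4S)-3,7-bis(benzyloxy)-2-[3,4,5-tris(benzyloxy)phenyl]chroman-4-yl]phenol
Conditions: NBS (1.0 equiv), i-Pr2NH (10 mol %), CH2Cl2, −78 → 0 °C
Reagents that add atoms: N-bromosuccinimide, O=C1CCC(=O)N1Br
Why: Amine-catalysed ortho-selective electrophilic bromination of a phenol delivers bromine through a hydrogen-bonded N-bromoamine to the only free ortho position, which is also para to the benzyloxy group and is the future lower C4a, and the free phenol ring is far more reactive than the ether-only rings.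

Step 10
Reactants: 16 3,4,5-tris(benzyloxy)benzaldehyde; 17 ethyl (triphenylphosphoranylidene)acetate
Product: 18 ethyl (2E)-3-[3,4,5-tris(benzyloxy)phenyl]prop-2-enoate
Conditions: PhMe, 80 °C
Reagents that add atoms: none
Why: Wittig olefination with a stabilised ylide gives the E-cinnamate selectively.

Step 11
Reactants: 18 ethyl (2E)-3-[3,4,5-tris(benzyloxy)phenyl]prop-2-enoate
Product: 19 (2E)-3-[3,4,5-tris(benzyloxy)phenyl]prop-2-en-1-ol
Conditions: i-Bu2AlH, CH2Cl2, −78 → 0 °C; aq. potassium sodium tartrate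
Reagents that add atoms: none
Why: 1,2-Reduction of the conjugated ester by the aluminium hydride stops at the allylic alcohol and leaves the alkene geometry intact.

Step 12
Reactants: 19 (2E)-3-[3,4,5-tris(benzyloxy)phenyl]prop-2-en-1-ol
Product: 20 [(2S,3S)-3-[3,4,5-tris(benzyloxy)phenyl]oxiran-2-yl]methanol
Conditions: Ti(OiPr)4 (10 mol %), L-(+)-diisopropyl tartrate (12 mol %), t-BuOOH, 4 Å MS, CH2Cl2, −20 °C
Reagents that add atoms: tert-butyl hydroperoxide, CC(C)(C)OO
Why: Sharpless asymmetric epoxidation of an E-allylic alcohol with the L-(+)-tartrate complex delivers oxygen to the face that gives the (2S,3S)-epoxide, setting both centres, and the catalytic, sieve-dried variant limits opening of the electron-rich aryl epoxide.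

Step 13
Reactants: 20 [(2S,3S)-3-[3,4,5-tris(benzyloxy)phenyl]oxiran-2-yl]methanol
Product: 22 sodium (2R,3S)-3-[3,4,5-tris(benzyloxy)phenyl]oxirane-2-carboxylate, via epoxy aldehyde 21 (not isolated)
Conditions: TEMPO (cat.), NaClO2, NaOCl (cat.), Na2HPO4/NaH2PO4 buffer (pH 6.7), MeCN–H2O, 35 °C; isolated as the sodium salt
Reagents that add atoms: sodium chlorite, [Na+].[O-]Cl=O
Why: Oxoammonium oxidation to the aldehyde followed in the same pot by chlorite (Pinnick-type) oxidation gives the carboxylate at near-neutral pH, and keeping it as the salt avoids the decarboxylative ring opening that free 3-arylglycidic acids undergo.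

Step 14
Reactants: 22 sodium (2R,3S)-3-[3,4,5-tris(benzyloxy)phenyl]oxirane-2-carboxylate
Product: 24 (2R,3S)-N-methoxy-N-methyl-3-[3,4,5-tris(benzyloxy)phenyl]oxirane-2-carboxamide, via mixed pivalic anhydride 23 (not isolated)
Conditions: PivCl, THF, −15 °C; then MeNH(OMe)·HCl, N-methylmorpholine, −15 °C → rt
Reagents that add atoms: N,O-dimethylhydroxylamine hydrochloride, CNOC.Cl
Why: In this mixed-anhydride amidation the amine attacks the less hindered glycidoyl carbonyl of 23, the carboxylate is acylated directly so the acid is never set free, and neither epoxide carbon takes part, so the trans-(2R,3S) configuration is retained.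

Step 15
Reactants: 15 3-(benzyloxy)-6-bromo-2-[(2R,3S,4S)-3,7-bis(benzyloxy)-2-[3,4,5-tris(benzyloxy)phenyl]chroman-4-yl]phenol; 24 (2R,3S)-N-methoxy-N-methyl-3-[3,4,5-tris(benzyloxy)phenyl]oxirane-2-carboxamide
Product: 25 (2R,3R)-3-{3-(benzyloxy)-6-bromo-2-[(2R,3S,4S)-3,7-bis(benzyloxy)-2-[3,4,5-tris(benzyloxy)phenyl]chroman-4-yl]phenoxy}-2-hydroxy-N-methoxy-N-methyl-3-[3,4,5-tris(benzyloxy)phenyl]propanamide
Conditions: Cs2CO3 (0.5 equiv), DMF, 60 °C
Reagents that add atoms: none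
Why: SN2 opening of an aryl epoxide by a phenoxide takes place at the benzylic carbon C3, the usual site for 3-arylglycidic acid derivatives, with inversion, so C3 becomes R while C2 keeps its configuration, which gives the anti (2R,3R) arrangement that maps onto lower C2 and C3.

Step 16
Reactants: 25 (2R,3R)-3-{3-(benzyloxy)-6-bromo-2-[(2R,3S,4S)-3,7-bis(benzyloxy)-2-[3,4,5-tris(benzyloxy)phenyl]chroman-4-yl]phenoxy}-2-hydroxy-N-methoxy-N-methyl-3-[3,4,5-tris(benzyloxy)phenyl]propanamide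
Product: 26 (2R,3R)-2-(benzyloxy)-3-{3-(benzyloxy)-6-bromo-2-[(2R,3S,4S)-3,7-bis(benzyloxy)-2-[3,4,5-tris(benzyloxy)phenyl]chroman-4-yl]phenoxy}-N-methoxy-N-methyl-3-[3,4,5-tris(benzyloxy)phenyl]propanamide
Conditions: BnBr, Ag2O, n-Bu4NI (cat.), CH2Cl2, rt, dark
Reagents that add atoms: benzyl bromide, BrCc1ccccc1
Why: Silver-oxide-promoted O-alkylation (Purdie-type) benzylates the α-hydroxy amide without a strong base, so the α-centre is not enolised and the β-aryloxy group is not eliminated.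

Step 17
Reactants: 26 (2R,3R)-2-(benzyloxy)-3-{3-(benzyloxy)-6-bromo-2-[(2R,3S,4S)-3,7-bis(benzyloxy)-2-[3,4,5-tris(benzyloxy)phenyl]chroman-4-yl]phenoxy}-N-methoxy-N-methyl-3-[3,4,5-tris(benzyloxy)phenyl]propanamide
Product: 29 (2R,3R)-3,7-bis(benzyloxy)-8-[(2R,3S,4S)-3,7-bis(benzyloxy)-2-[3,4,5-tris(benzyloxy)phenyl]chroman-4-yl]-2-[3,4,5-tris(benzyloxy)phenyl]chroman-4-one, via ring D aryllithium 27 (not isolated), via lithium hemiaminal alkoxide 28 (not isolated)
Conditions: n-BuLi (1.05 equiv), THF, −95 → −78 °C; AcOH, −78 °C → rt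
Reagents that add atoms: none
Why: Bromine–lithium exchange at ring D C4a should be faster at this temperature than addition of n-BuLi to the amide or removal of the C3 proton, and the aryllithium 27, held beside the side chain by O1, attacks the amide carbonyl to give the five-membered lithium chelate 28, which persists until the cold acetic acid quench and only then collapses to the ketone, so a second addition is excluded. The closest known reaction type is the Parham cyclisation (cycloacylation) of 2-bromoaryl substrates carrying a tethered Weinreb amide, which is established for chroman-4-ones from 3-(2-bromoaryloxy)propanoic acid derivatives. Ring F is closed by a 6-exo-trig attack that forms the lower C4–C4a bond. No stereocentre is created in the product, since lower C2 and C3 come from epoxide 24 and the hemiaminal carbon of 28 is lost on collapse. The step needs regiocontrol, which the position of the bromine (ortho to O1, fixed in step 9) supplies, and retention at C3, which the low temperature, the fast intramolecular capture and the acidic quench before warming should secure. The five existing stereocentres and all benzyl ethers are inert to these conditions.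

Step 18
Reactants: 29 (2R,3R)-3,7-bis(benzyloxy)-8-[(2R,3S,4S)-3,7-bis(benzyloxy)-2-[3,4,5-tris(benzyloxy)phenyl]chroman-4-yl]-2-[3,4,5-tris(benzyloxy)phenyl]chroman-4-one
Product: 30 (2R,3R)-3,7-dihydroxy-8-[(2R,3S,4S)-3,7-dihydroxy-2-(3,4,5-trihydroxyphenyl)chroman-4-yl]-2-(3,4,5-trihydroxyphenyl)chroman-4-one
Conditions: H2 (1 atm), Pd(OH)2/C, THF–MeOH, rt
Reagents that add atoms: none
Why: Catalytic hydrogenolysis cleaves the ten benzyl ethers, while the cyclic benzylic C2–O1 bonds and the ring-deactivated aryl ketone are known to survive such neutral conditions in the flavan-3-ol and dihydroflavonol series.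

Compound list

1 | 7-hydroxy-4H-chromen-4-one (7-hydroxychromone) | O=c1ccoc2cc(O)ccc12 | starting material
2 | 7-(benzyloxy)-4H-chromen-4-one | O=c1ccoc2cc(OCc3ccccc3)ccc12 | intermediate
3 | [3,4,5-tris(benzyloxy)phenyl]boronic acid | OB(O)c1cc(OCc2ccccc2)c(OCc2ccccc2)c(OCc2ccccc2)c1 | starting material
4 | (2S)-7-(benzyloxy)-2-[3,4,5-tris(benzyloxy)phenyl]chroman-4-one | O=C1C[C@@H](c2cc(OCc3ccccc3)c(OCc3ccccc3)c(OCc3ccccc3)c2)Oc2cc(OCc3ccccc3)ccc12 | intermediate
5 | 3-(benzyloxy)phenol | Oc1cccc(OCc2ccccc2)c1 | starting material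
6 | 1-(benzyloxy)-3-(methoxymethoxy)benzene | COCOc1cccc(OCc2ccccc2)c1 | intermediate
7 | [2-(benzyloxy)-6-(methoxymethoxy)phenyl]lithium | [Li]c1c(OCOC)cccc1OCc1ccccc1 | intermediate
8 | dichloro[2-(benzyloxy)-6-(methoxymethoxy)phenyl]cerium | Cl[Ce](Cl)c1c(OCOC)cccc1OCc1ccccc1 | intermediate
9 | (2S)-7-(benzyloxy)-4-[2-(benzyloxy)-6-(methoxymethoxy)phenyl]-2-[3,4,5-tris(benzyloxy)phenyl]chroman-4-ol, C4 epimer mixture | OC1(c2c(OCOC)cccc2OCc2ccccc2)C[C@@H](c2cc(OCc3ccccc3)c(OCc3ccccc3)c(OCc3ccccc3)c2)Oc2cc(OCc3ccccc3)ccc12 | intermediate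
10 | (2S)-7-(benzyloxy)-4-[2-(benzyloxy)-6-(methoxymethoxy)phenyl]-2-[3,4,5-tris(benzyloxy)phenyl]-2H-chromene | C1(c2c(OCOC)cccc2OCc2ccccc2)=C[C@@H](c2cc(OCc3ccccc3)c(OCc3ccccc3)c(OCc3ccccc3)c2)Oc2cc(OCc3ccccc3)ccc12 | intermediate
11 | (2S,3S,4S)-7-(benzyloxy)-4-[2-(benzyloxy)-6-(methoxymethoxy)phenyl]-2-[3,4,5-tris(benzyloxy)phenyl]chroman-3-ylborane (BH2 at C3, same spatial arrangement as 12) | COCOc1cccc(OCc2ccccc2)c1[C@@H]1c2ccc(OCc3ccccc3)cc2O[C@H](c2cc(OCc3ccccc3)c(OCc3ccccc3)c(OCc3ccccc3)c2)[C@H]1B | intermediate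
12 | (2R,3S,4S)-7-(benzyloxy)-4-[2-(benzyloxy)-6-(methoxymethoxy)phenyl]-2-[3,4,5-tris(benzyloxy)phenyl]chroman-3-ol | COCOc1cccc(OCc2ccccc2)c1[C@@H]1c2ccc(OCc3ccccc3)cc2O[C@H](c2cc(OCc3ccccc3)c(OCc3ccccc3)c(OCc3ccccc3)c2)[C@H]1O | intermediate
13 | (2R,3S,4S)-3,7-bis(benzyloxy)-4-[2-(benzyloxy)-6-(methoxymethoxy)phenyl]-2-[3,4,5-tris(benzyloxy)phenyl]chromane | COCOc1cccc(OCc2ccccc2)c1[C@@H]1c2ccc(OCc3ccccc3)cc2O[C@H](c2cc(OCc3ccccc3)c(OCc3ccccc3)c(OCc3ccccc3)c2)[C@H]1OCc1ccccc1 | intermediate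
14 | 3-(benzyloxy)-2-[(2R,3S,4S)-3,7-bis(benzyloxy)-2-[3,4,5-tris(benzyloxy)phenyl]chroman-4-yl]phenol | Oc1cccc(OCc2ccccc2)c1[C@@H]1c2ccc(OCc3ccccc3)cc2O[C@H](c2cc(OCc3ccccc3)c(OCc3ccccc3)c(OCc3ccccc3)c2)[C@H]1OCc1ccccc1 | intermediate
15 | 3-(benzyloxy)-6-bromo-2-[(2R,3S,4S)-3,7-bis(benzyloxy)-2-[3,4,5-tris(benzyloxy)phenyl]chroman-4-yl]phenol | Oc1c(Br)ccc(OCc2ccccc2)c1[C@@H]1c2ccc(OCc3ccccc3)cc2O[C@H](c2cc(OCc3ccccc3)c(OCc3ccccc3)c(OCc3ccccc3)c2)[C@H]1OCc1ccccc1 | intermediate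
16 | 3,4,5-tris(benzyloxy)benzaldehyde | O=Cc1cc(OCc2ccccc2)c(OCc2ccccc2)c(OCc2ccccc2)c1 | starting material
17 | ethyl (triphenylphosphoranylidene)acetate | CCOC(=O)C=P(c1ccccc1)(c1ccccc1)c1ccccc1 | starting material
18 | ethyl (2E)-3-[3,4,5-tris(benzyloxy)phenyl]prop-2-enoate | CCOC(=O)/C=C/c1cc(OCc2ccccc2)c(OCc2ccccc2)c(OCc2ccccc2)c1 | intermediate
19 | (2E)-3-[3,4,5-tris(benzyloxy)phenyl]prop-2-en-1-ol | OC/C=C/c1cc(OCc2ccccc2)c(OCc2ccccc2)c(OCc2ccccc2)c1 | intermediate
20 | [(2S,3S)-3-[3,4,5-tris(benzyloxy)phenyl]oxiran-2-yl]methanol | OC[C@@H]1O[C@H]1c1cc(OCc2ccccc2)c(OCc2ccccc2)c(OCc2ccccc2)c1 | intermediate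
21 | (2R,3S)-3-[3,4,5-tris(benzyloxy)phenyl]oxirane-2-carbaldehyde | O=C[C@@H]1O[C@H]1c1cc(OCc2ccccc2)c(OCc2ccccc2)c(OCc2ccccc2)c1 | intermediate
22 | sodium (2R,3S)-3-[3,4,5-tris(benzyloxy)phenyl]oxirane-2-carboxylate | [Na+].[O-]C(=O)[C@@H]1O[C@H]1c1cc(OCc2ccccc2)c(OCc2ccccc2)c(OCc2ccccc2)c1 | intermediate
23 | (2R,3S)-3-[3,4,5-tris(benzyloxy)phenyl]oxirane-2-carboxylic pivalic anhydride | CC(C)(C)C(=O)OC(=O)[C@@H]1O[C@H]1c1cc(OCc2ccccc2)c(OCc2ccccc2)c(OCc2ccccc2)c1 | intermediate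
24 | (2R,3S)-N-methoxy-N-methyl-3-[3,4,5-tris(benzyloxy)phenyl]oxirane-2-carboxamide | CON(C)C(=O)[C@@H]1O[C@H]1c1cc(OCc2ccccc2)c(OCc2ccccc2)c(OCc2ccccc2)c1 | intermediate
25 | (2R,3R)-3-{3-(benzyloxy)-6-bromo-2-[(2R,3S,4S)-3,7-bis(benzyloxy)-2-[3,4,5-tris(benzyloxy)phenyl]chroman-4-yl]phenoxy}-2-hydroxy-N-methoxy-N-methyl-3-[3,4,5-tris(benzyloxy)phenyl]propanamide | Brc1ccc(OCc5ccccc5)c([C@@H]3c4ccc(OCc5ccccc5)cc4O[C@H](c4cc(OCc5ccccc5)c(OCc5ccccc5)c(OCc5ccccc5)c4)[C@H]3OCc3ccccc3)c1O[C@H](c1cc(OCc5ccccc5)c(OCc5ccccc5)c(OCc5ccccc5)c1)[C@@H](O)C(=O)N(C)OC | intermediate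
26 | (2R,3R)-2-(benzyloxy)-3-{3-(benzyloxy)-6-bromo-2-[(2R,3S,4S)-3,7-bis(benzyloxy)-2-[3,4,5-tris(benzyloxy)phenyl]chroman-4-yl]phenoxy}-N-methoxy-N-methyl-3-[3,4,5-tris(benzyloxy)phenyl]propanamide | Brc1ccc(OCc5ccccc5)c([C@@H]3c4ccc(OCc5ccccc5)cc4O[C@H](c4cc(OCc5ccccc5)c(OCc5ccccc5)c(OCc5ccccc5)c4)[C@H]3OCc3ccccc3)c1O[C@H](c1cc(OCc5ccccc5)c(OCc5ccccc5)c(OCc5ccccc5)c1)[C@@H](OCc1ccccc1)C(=O)N(C)OC | intermediate
27 | aryllithium from 26 (lithium in place of bromine at ring D C4a) | [Li]c1ccc(OCc5ccccc5)c([C@@H]3c4ccc(OCc5ccccc5)cc4O[C@H](c4cc(OCc5ccccc5)c(OCc5ccccc5)c(OCc5ccccc5)c4)[C@H]3OCc3ccccc3)c1O[C@H](c1cc(OCc5ccccc5)c(OCc5ccccc5)c(OCc5ccccc5)c1)[C@@H](OCc1ccccc1)C(=O)N(C)OC | intermediate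
28 | lithium alkoxide of the cyclic N-methoxy-N-methyl hemiaminal at lower C4 (ring F closed, C4 configuration undefined) | [Li]OC1(N(C)OC)c2ccc(OCc5ccccc5)c([C@@H]3c4ccc(OCc5ccccc5)cc4O[C@H](c4cc(OCc5ccccc5)c(OCc5ccccc5)c(OCc5ccccc5)c4)[C@H]3OCc3ccccc3)c2O[C@H](c2cc(OCc5ccccc5)c(OCc5ccccc5)c(OCc5ccccc5)c2)[C@H]1OCc1ccccc1 | intermediate
29 | (2R,3R)-3,7-bis(benzyloxy)-8-[(2R,3S,4S)-3,7-bis(benzyloxy)-2-[3,4,5-tris(benzyloxy)phenyl]chroman-4-yl]-2-[3,4,5-tris(benzyloxy)phenyl]chroman-4-one | O=C1c2ccc(OCc5ccccc5)c([C@@H]3c4ccc(OCc5ccccc5)cc4O[C@H](c4cc(OCc5ccccc5)c(OCc5ccccc5)c(OCc5ccccc5)c4)[C@H]3OCc3ccccc3)c2O[C@H](c2cc(OCc5ccccc5)c(OCc5ccccc5)c(OCc5ccccc5)c2)[C@H]1OCc1ccccc1 | intermediate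
30 | (2R,3R)-3,7-dihydroxy-8-[(2R,3S,4S)-3,7-dihydroxy-2-(3,4,5-trihydroxyphenyl)chroman-4-yl]-2-(3,4,5-trihydroxyphenyl)chroman-4-one | O=C1c2ccc(O)c([C@@H]3c4ccc(O)cc4O[C@H](c4cc(O)c(O)c(O)c4)[C@H]3O)c2O[C@H](c2cc(O)c(O)c(O)c2)[C@H]1O | target

Total step count: 18. Longest linear sequence: 12 steps (steps 1, 2, 4 to 9 and 15 to 18).

Steps most likely to fail

1. Step 17 (key step). The aryllithium may be protonated by the C3–H next to the amide faster than it acylates, after which β-elimination of the ring D phenoxide would consume the side chain; n-BuLi may also add to the amide before the exchange is complete. The fallback sets out from 26. The Weinreb amide is reduced with LiAlH4 (THF, −78 °C) to the aldehyde (2R,3R)-2-(benzyloxy)-3-{3-(benzyloxy)-6-bromo-2-[(2R,3S,4S)-3,7-bis(benzyloxy)-2-[3,4,5-tris(benzyloxy)phenyl]chroman-4-yl]phenoxy}-3-[3,4,5-tris(benzyloxy)phenyl]propanal F1. Bromine–lithium exchange (n-BuLi, THF, −95 °C) is then followed by intramolecular 1,2-addition to the much more electrophilic formyl group, which should outrun proton transfer and gives the lower-unit chroman-4-ol F2 as a C4 epimer mixture. Dess–Martin oxidation (CH2Cl2, NaHCO3) converges both epimers and comes back to the route at 29.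

2. Step 15. The phenoxide is flanked by bromine and by the flavan-4-yl group, so substitution may be slow; prolonged heating could then bring ionisation of the electron-rich benzylic epoxide (loss of stereospecificity, Meinwald rearrangement) or base-induced degradation of the glycidic amide. The fallback sets out from 15 and the epoxy alcohol 20, which carries no base-sensitive amide and so tolerates forcing conditions (NaOH, H2O–dioxane, 80 °C). Phenoxide opening of 3-arylglycidols at the benzylic carbon with inversion is well established and should give (2S,3R)-3-{3-(benzyloxy)-6-bromo-2-[(2R,3S,4S)-3,7-bis(benzyloxy)-2-[3,4,5-tris(benzyloxy)phenyl]chroman-4-yl]phenoxy}-3-[3,4,5-tris(benzyloxy)phenyl]propane-1,2-diol F3. Selective oxidation of the primary alcohol (TEMPO, PhI(OAc)2, MeCN–H2O) gives the corresponding (2R,3R)-2-hydroxypropanoic acid F4, and coupling with MeNH(OMe)·HCl (EDC·HCl, HOBt, N-methylmorpholine, CH2Cl2) comes back to the route at 25.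

3. Step 9. Bromination may take place para to the hydroxyl (ring D C6), on the dialkoxy ring A, or twice. The fallback sets out from 14. O-Carbamoylation (NaH, ClCONEt2, THF) gives 3-(benzyloxy)-2-[(2R,3S,4S)-3,7-bis(benzyloxy)-2-[3,4,5-tris(benzyloxy)phenyl]chroman-4-yl]phenyl N,N-diethylcarbamate F5. Directed ortho-metalation (s-BuLi, TMEDA, THF, −78 °C), for which the carbamate is the strongest director present and has a single free ortho position, followed by a quench with BrCCl2CCl2Br, gives the 6-bromo carbamate F6. Cleavage with KOH in EtOH at reflux comes back to the route at 15.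

Further compounds

F1 | step 17 | (2R,3R)-2-(benzyloxy)-3-{3-(benzyloxy)-6-bromo-2-[(2R,3S,4S)-3,7-bis(benzyloxy)-2-[3,4,5-tris(benzyloxy)phenyl]chroman-4-yl]phenoxy}-3-[3,4,5-tris(benzyloxy)phenyl]propanal | Brc1ccc(OCc5ccccc5)c([C@@H]3c4ccc(OCc5ccccc5)cc4O[C@H](c4cc(OCc5ccccc5)c(OCc5ccccc5)c(OCc5ccccc5)c4)[C@H]3OCc3ccccc3)c1O[C@H](c1cc(OCc5ccccc5)c(OCc5ccccc5)c(OCc5ccccc5)c1)[C@@H](OCc1ccccc1)C=O
F2 | step 17 | 4-hydroxy analogue of 29 (lower-unit chroman-4-ol, C4 epimer mixture, all other centres as in 29) | OC1c2ccc(OCc5ccccc5)c([C@@H]3c4ccc(OCc5ccccc5)cc4O[C@H](c4cc(OCc5ccccc5)c(OCc5ccccc5)c(OCc5ccccc5)c4)[C@H]3OCc3ccccc3)c2O[C@H](c2cc(OCc5ccccc5)c(OCc5ccccc5)c(OCc5ccccc5)c2)[C@H]1OCc1ccccc1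
F3 | step 15 | (2S,3R)-3-{3-(benzyloxy)-6-bromo-2-[(2R,3S,4S)-3,7-bis(benzyloxy)-2-[3,4,5-tris(benzyloxy)phenyl]chroman-4-yl]phenoxy}-3-[3,4,5-tris(benzyloxy)phenyl]propane-1,2-diol | Brc1ccc(OCc5ccccc5)c([C@@H]3c4ccc(OCc5ccccc5)cc4O[C@H](c4cc(OCc5ccccc5)c(OCc5ccccc5)c(OCc5ccccc5)c4)[C@H]3OCc3ccccc3)c1O[C@H](c1cc(OCc5ccccc5)c(OCc5ccccc5)c(OCc5ccccc5)c1)[C@@H](O)CO
F4 | step 15 | (2R,3R)-3-{3-(benzyloxy)-6-bromo-2-[(2R,3S,4S)-3,7-bis(benzyloxy)-2-[3,4,5-tris(benzyloxy)phenyl]chroman-4-yl]phenoxy}-2-hydroxy-3-[3,4,5-tris(benzyloxy)phenyl]propanoic acid | Brc1ccc(OCc5ccccc5)c([C@@H]3c4ccc(OCc5ccccc5)cc4O[C@H](c4cc(OCc5ccccc5)c(OCc5ccccc5)c(OCc5ccccc5)c4)[C@H]3OCc3ccccc3)c1O[C@H](c1cc(OCc5ccccc5)c(OCc5ccccc5)c(OCc5ccccc5)c1)[C@@H](O)C(=O)O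
F5 | step 9 | 3-(benzyloxy)-2-[(2R,3S,4S)-3,7-bis(benzyloxy)-2-[3,4,5-tris(benzyloxy)phenyl]chroman-4-yl]phenyl N,N-diethylcarbamate | CCN(CC)C(=O)Oc1cccc(OCc2ccccc2)c1[C@@H]1c2ccc(OCc3ccccc3)cc2O[C@H](c2cc(OCc3ccccc3)c(OCc3ccccc3)c(OCc3ccccc3)c2)[C@H]1OCc1ccccc1
F6 | step 9 | 3-(benzyloxy)-6-bromo-2-[(2R,3S,4S)-3,7-bis(benzyloxy)-2-[3,4,5-tris(benzyloxy)phenyl]chroman-4-yl]phenyl N,N-diethylcarbamate | CCN(CC)C(=O)Oc1c(Br)ccc(OCc2ccccc2)c1[C@@H]1c2ccc(OCc3ccccc3)cc2O[C@H](c2cc(OCc3ccccc3)c(OCc3ccccc3)c(OCc3ccccc3)c2)[C@H]1OCc1ccccc1
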